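**Retrosynthetic overview**

1. Working backwards, the route removes the two aryl bromines (late bromination of the phenol), the O-methyl group, a ketone on the ring CH2 next to the cyclopropane, and an ester on the neighbouring CH2 (activating group and chirality handle).
2. Key disconnection: one operation makes the cyclopropane bond between the two ring-fusion carbons (CH and C–CH3) and the cyclopentane bond between the quaternary benzylic carbon and its CH2, starting from an acyclic γ-bromo-β-keto ester. The cyclopropane closes first and the cyclopentanone second; the arene is present from the start.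
3. Enabling feature: the electron-rich, Z-configured tetrasubstituted styrene Ar(CH3)C=C(CH3)–CH2–. Its methyl-bearing alkene carbon is homoallylic to the CHBr carbon α to the ketone, so loss of bromide is answered by 3-exo closure to a tertiary cation at the benzylic carbon, stabilised by aryl and cyclopropyl. The enol carbon between ketone and ester then closes the five-membered ring on that cation; aryl cis to CH2 on the alkene becomes aryl syn to the cyclopropane CH2, with the two methyl groups cis.
4. The Z-alkene comes from 3,4,7-trimethylcoumarin, whose lactone ring fixes the geometry; the keto ester unit comes from the dianion of (−)-menthyl acetoacetate.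
5. The menthyl ester allows separation of the two diastereomeric cycloadducts and is then removed together with the ketone.

Key step: step 7

Assumption: the menthyl ester is relied on only as a covalent chirality handle (no asymmetric induction is assumed in step 7); the wanted diastereomer is identified by X-ray analysis of 13 or by correlation of 19 with natural laurinterol.

**Route**

Step 1
Reactants: 1 3-methylphenol (m-cresol); 2 ethyl 2-methyl-3-oxobutanoate
Product: 3 3,4,7-trimethyl-2H-chromen-2-one
Conditions: conc. H2SO4, 0 °C to rt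
Reagents that add atoms: none
Why: Pechmann condensation; ring closure should occur at the less hindered position ortho to OH and para to the methyl group, and the lactone ring places aryl and carbonyl carbon cis on the tetrasubstituted alkene.

Step 2
Reactants: 3 3,4,7-trimethyl-2H-chromen-2-one
Product: 4 2-[(2Z)-4-hydroxy-3-methylbut-2-en-2-yl]-5-methylphenol
Conditions: LiAlH4, THF, 0 °C; aq. KNaC4H4O6 (potassium sodium tartrate)
Reagents that add atoms: none
Why: Hydride reduction of the lactone to the diol should keep the alkene geometry imposed by the ring (aryl and CH2OH cis); low temperature avoids hydroalumination of the styrene.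

Step 3
Reactants: 4 2-[(2Z)-4-hydroxy-3-methylbut-2-en-2-yl]-5-methylphenol
Product: 5 (2Z)-3-(2-methoxy-4-methylphenyl)-2-methylbut-2-en-1-ol
Conditions: MeI, K2CO3, acetone, rt
Reagents that add atoms: iodomethane, CI
Why: Williamson etherification is selective for the phenoxide, because K2CO3 does not deprotonate the allylic alcohol.

Step 4
Reactants: 5 (2Z)-3-(2-methoxy-4-methylphenyl)-2-methylbut-2-en-1-ol
Product: 6 1-[(2Z)-4-bromo-3-methylbut-2-en-2-yl]-2-methoxy-4-methylbenzene
Conditions: CBr4, PPh3, CH2Cl2, −20 to 0 °C; used without chromatography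
Reagents that add atoms: tetrabromomethane, BrC(Br)(Br)Br
Why: Appel reaction; SN2 displacement at the primary allylic carbon under neutral conditions should keep the Z geometry.

Step 5
Reactants: 6 1-[(2Z)-4-bromo-3-methylbut-2-en-2-yl]-2-methoxy-4-methylbenzene; 7 (1R,2S,5R)-menthyl 3-oxobutanoate ((−)-menthyl acetoacetate)
Product: 9 (1R,2S,5R)-menthyl (6Z)-7-(2-methoxy-4-methylphenyl)-6-methyl-3-oxooct-6-enoate, via sodium lithium dianion 8 (not isolated)
Conditions: 7, NaH, THF, 0 °C; n-BuLi, 0 °C; 6, −78 to 0 °C; AcOH
Reagents that add atoms: none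
Why: γ-Alkylation of an acetoacetate dianion; the more basic terminal carbanion should attack the primary allylic bromide by SN2, and the hindered menthyl ester tolerates the conditions.

Step 6
Reactants: 9 (1R,2S,5R)-menthyl (6Z)-7-(2-methoxy-4-methylphenyl)-6-methyl-3-oxooct-6-enoate
Product: 11 (1R,2S,5R)-menthyl (6Z)-4-bromo-7-(2-methoxy-4-methylphenyl)-6-methyl-3-oxooct-6-enoate (both C-4 epimers), via bis(trimethylsilyl) dienol ether 10 (not isolated)
Conditions: Me3SiOSO2CF3 (2.4 equiv), Et3N, CH2Cl2, 0 °C; then NBS (1.0 equiv), −78 °C; aq. NaHCO3; used directly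
Reagents that add atoms: N-bromosuccinimide, O=C1CCC(=O)N1Br; trimethylsilyl triflate, C[Si](C)(C)OS(=O)(=O)C(F)(F)F (silicon is carried only by 10)
Why: Electrophilic halogenation of a 1,3-bis(silyloxy)diene occurs at its terminal (γ) carbon, and at −78 °C this dienol ether should be far more nucleophilic than the styrene or the anisole ring; the new C–Br centre forms as both epimers.

Step 7
Reactants: 11 (1R,2S,5R)-menthyl (6Z)-4-bromo-7-(2-methoxy-4-methylphenyl)-6-methyl-3-oxooct-6-enoate
Product: 13 (1R,2S,5R)-menthyl (1R,4R,5S)-4-(2-methoxy-4-methylphenyl)-4,5-dimethyl-2-oxobicyclo[3.1.0]hexane-3-carboxylate (C-3 epimers and enol form), via cyclopropylcarbinyl cation 12 (not isolated)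
Conditions: AgOSO2CF3 (1.2 equiv), 2,6-di-tert-butyl-4-methylpyridine, CH2Cl2–(CF3)2CHOH 4:1, −40 to 0 °C, 0.02 M; diastereomers separated on silica gel or by crystallisation
Reagents that add atoms: none
Why: Proposed new method: silver-assisted departure of bromide from the carbon next to the ketone of 11 is expected to occur with homoallylic participation of the electron-rich tetrasubstituted styrene (its methyl-bearing carbon bonds to the CHBr carbon in a 3-exo closure, the mode of the i-steroid rearrangement), which gives the tertiary, aryl- and cyclopropyl-stabilised cation 12, and the enol carbon between the two carbonyl groups then closes the five-membered ring on this cation (5-(enolendo)-exo-trig C-alkylation). The closest known reaction type is the stepwise (3+2) cyclocoupling of 2-oxyallyl cations from α-halo ketones with styrenes and indoles, which gives 3-arylcyclopentanones with a quaternary benzylic carbon; new here is the one-carbon tether, which turns the first bond formation into a cyclopropane closure. The cis ring fusion of the two cyclopropane centres is a geometric necessity, and the quaternary benzylic centre follows from suprafacial addition to the Z-alkene: aryl and CH2 are cis in 11, so the aryl group ends syn to the cyclopropane CH2 and the two methyl groups cis, an outcome also favoured by the preferred conformer of 12, in which the planar aryl group avoids the ring methyl. The step needs attack of the alkene on the bromide-bearing carbon and not on the other terminus of the three-carbon unit, which the ester secures by deactivating and blocking that carbon and by making it the nucleophile of the second closure, and it needs C- and not O-alkylation in that closure, which is expected because an O-alkylated tertiary benzylic enol ether can re-ionise under the conditions while the C–C bond cannot. The absolute configuration is not controlled by the reaction (each epimer of 11, or a planar oxyallyl-type intermediate, can use either alkene face), so both diastereomers are expected; the menthyl ester allows their separation, and the (1R,4R,5S) isomer 13 is carried on.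

Step 8
Reactants: 13 (1R,2S,5R)-menthyl (1R,4R,5S)-4-(2-methoxy-4-methylphenyl)-4,5-dimethyl-2-oxobicyclo[3.1.0]hexane-3-carboxylate
Product: 15 (1R,4R,5S)-4-(2-methoxy-4-methylphenyl)-4,5-dimethylbicyclo[3.1.0]hexan-2-one, via β-keto acid 14 (not isolated)
Conditions: H2O (5 equiv), DMSO, 150 °C
Reagents that add atoms: water, O (its oxygen is carried by 14 and leaves with the CO2, not in 15)
Why: Salt-free Krapcho-type dealkoxycarbonylation; the enolisable β-keto ester should lose menthol through the α-oxoketene, water adds, and acid 14 decarboxylates, while the ring-fusion centres cannot epimerise.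

Step 9
Reactants: 15 (1R,4R,5S)-4-(2-methoxy-4-methylphenyl)-4,5-dimethylbicyclo[3.1.0]hexan-2-one
Product: 17 (1S,2R,5R)-2-(2-methoxy-4-methylphenyl)-1,2-dimethylbicyclo[3.1.0]hexane, via hydrazone 16 (not isolated)
Conditions: N2H4·H2O, KOH, diethylene glycol, 130 °C then 200 °C
Reagents that add atoms: hydrazine, NN (nitrogen is carried only by 16)
Why: Wolff–Kishner reduction in the Huang-Minlon form; hydrazone 16 should lose N2 under base to give the CH2 group, and cyclopropyl ketones of the thujone type survive these conditions, as does the aryl methyl ether.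

Step 10
Reactants: 17 (1S,2R,5R)-2-(2-methoxy-4-methylphenyl)-1,2-dimethylbicyclo[3.1.0]hexane
Product: 18 2-[(1S,2R,5R)-1,2-dimethylbicyclo[3.1.0]hexan-2-yl]-5-methylphenol (debromolaurinterol)
Conditions: NaSEt, DMF, 130 °C; then 1 M HCl, 0 °C
Reagents that add atoms: none
Why: Nucleophilic demethylation of the aryl methyl ether by thiolate (SN2 at the methyl carbon) avoids the Lewis and Brønsted acids that would open the cyclopropane with participation of the phenol oxygen.

Step 11
Reactants: 18 2-[(1S,2R,5R)-1,2-dimethylbicyclo[3.1.0]hexan-2-yl]-5-methylphenol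
Product: 20 2,4-dibromo-6-[(1S,2R,5R)-1,2-dimethylbicyclo[3.1.0]hexan-2-yl]-3-methylphenol (CNP0136079.1), via laurinterol 19 (not isolated)
Conditions: NBS (2.1 equiv), i-Pr2NH (10 mol %), CH2Cl2, −20 to 0 °C, dark
Reagents that add atoms: N-bromosuccinimide, O=C1CCC(=O)N1Br
Why: Electrophilic aromatic bromination; the hydroxyl group should direct the first bromine para (19) and the second ortho, both positions also ortho to the ring methyl, while the remaining free position is meta to OH, and the amine-buffered reagent keeps the medium free of HBr so the cyclopropane survives.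

**Compound list**

1 | 3-methylphenol (m-cresol) | Cc1cccc(O)c1 | starting material
2 | ethyl 2-methyl-3-oxobutanoate | CCOC(=O)C(C)C(C)=O | starting material
3 | 3,4,7-trimethyl-2H-chromen-2-one | Cc1ccc2c(C)c(C)c(=O)oc2c1 | intermediate
4 | 2-[(2Z)-4-hydroxy-3-methylbut-2-en-2-yl]-5-methylphenol | C/C(c1ccc(C)cc1O)=C(C)/CO | intermediate
5 | (2Z)-3-(2-methoxy-4-methylphenyl)-2-methylbut-2-en-1-ol | C/C(c1ccc(C)cc1OC)=C(C)/CO | intermediate
6 | 1-[(2Z)-4-bromo-3-methylbut-2-en-2-yl]-2-methoxy-4-methylbenzene | C/C(c1ccc(C)cc1OC)=C(C)/CBr | intermediate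
7 | (1R,2S,5R)-menthyl 3-oxobutanoate ((−)-menthyl acetoacetate) | CC(=O)CC(=O)O[C@@H]1C[C@H](C)CC[C@H]1C(C)C | starting material
8 | sodium lithium dianion of 7 (C-2 and C-4 deprotonated; not isolated) | [Na+].[Li+].[CH2-]C(=O)[CH-]C(=O)O[C@@H]1C[C@H](C)CC[C@H]1C(C)C | intermediate
9 | (1R,2S,5R)-menthyl (6Z)-7-(2-methoxy-4-methylphenyl)-6-methyl-3-oxooct-6-enoate | C/C(c1ccc(C)cc1OC)=C(C)/CCC(=O)CC(=O)O[C@@H]1C[C@H](C)CC[C@H]1C(C)C | intermediate
10 | (6Z)-1-[(1R,2S,5R)-menthyloxy]-7-(2-methoxy-4-methylphenyl)-6-methyl-1,3-bis(trimethylsilyloxy)octa-1,3,6-triene (dienol ether geometry not defined; not isolated) | C/C(c1ccc(C)cc1OC)=C(C)/CC=C(O[Si](C)(C)C)C=C(O[Si](C)(C)C)O[C@@H]1C[C@H](C)CC[C@H]1C(C)C | intermediate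
11 | (1R,2S,5R)-menthyl (6Z)-4-bromo-7-(2-methoxy-4-methylphenyl)-6-methyl-3-oxooct-6-enoate (both C-4 epimers) | C/C(c1ccc(C)cc1OC)=C(C)/CC(Br)C(=O)CC(=O)O[C@@H]1C[C@H](C)CC[C@H]1C(C)C | intermediate
12 | tertiary benzylic cyclopropylcarbinyl cation: 1-(2-methoxy-4-methylphenyl)ethylium carrying a 1-methylcyclopropyl group whose menthyl 3-oxopropanoate side chain is cis to the cationic carbon (configuration as in 13; not isolated) | COc1cc(C)ccc1[C+](C)[C@@]2(C)C[C@H]2C(=O)CC(=O)O[C@@H]3C[C@H](C)CC[C@H]3C(C)C | intermediate
13 | (1R,2S,5R)-menthyl (1R,4R,5S)-4-(2-methoxy-4-methylphenyl)-4,5-dimethyl-2-oxobicyclo[3.1.0]hexane-3-carboxylate (C-3 not defined) | COc1cc(C)ccc1[C@]2(C)C(C(=O)O[C@@H]3C[C@H](C)CC[C@H]3C(C)C)C(=O)[C@@H]4C[C@@]42C | intermediate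
14 | (1R,4R,5S)-4-(2-methoxy-4-methylphenyl)-4,5-dimethyl-2-oxobicyclo[3.1.0]hexane-3-carboxylic acid (not isolated) | COc1cc(C)ccc1[C@]2(C)C(C(O)=O)C(=O)[C@@H]3C[C@@]32C | intermediate
15 | (1R,4R,5S)-4-(2-methoxy-4-methylphenyl)-4,5-dimethylbicyclo[3.1.0]hexan-2-one | COc1cc(C)ccc1[C@]2(C)CC(=O)[C@@H]3C[C@@]32C | intermediate
16 | hydrazone of 15 (not isolated) | COc1cc(C)ccc1[C@]2(C)CC(=NN)[C@@H]3C[C@@]32C | intermediate
17 | (1S,2R,5R)-2-(2-methoxy-4-methylphenyl)-1,2-dimethylbicyclo[3.1.0]hexane | COc1cc(C)ccc1[C@]2(C)CC[C@@H]3C[C@@]32C | intermediate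
18 | 2-[(1S,2R,5R)-1,2-dimethylbicyclo[3.1.0]hexan-2-yl]-5-methylphenol | Cc1ccc([C@]2(C)CC[C@@H]3C[C@@]32C)c(O)c1 | intermediate
19 | 4-bromo-2-[(1S,2R,5R)-1,2-dimethylbicyclo[3.1.0]hexan-2-yl]-5-methylphenol (laurinterol; not isolated) | Cc1cc(O)c([C@]2(C)CC[C@@H]3C[C@@]32C)cc1Br | intermediate
20 | 2,4-dibromo-6-[(1S,2R,5R)-1,2-dimethylbicyclo[3.1.0]hexan-2-yl]-3-methylphenol | Cc1c(Br)cc([C@]2(C)CC[C@@H]3C[C@@]32C)c(O)c1Br | target

**Step count and risks**

Total step count: 11. Longest linear sequence: 11 steps (1 and 2 to 20); 7 enters at step 5.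

Steps most likely to fail:

Step 7 (proposed new method). The ionisation may proceed without π-participation and end in loss of HBr to the conjugated dienone. The second closure may stop at oxygen, or bond rotation in the cation may erode the configuration of the benzylic centre. Fallback by known chemistry, setting out from 5 and rejoining at 15: Johnson–Claisen rearrangement of 5 (MeC(OEt)3, cat. EtCO2H, 140 °C) should build the quaternary benzylic carbon and give racemic ethyl 3-(2-methoxy-4-methylphenyl)-3,4-dimethylpent-4-enoate F1. Saponification (LiOH) and classical resolution through the salt with 1-phenylethylamine (one enantiomer, whichever crystallises the wanted acid) give (3R)-3-(2-methoxy-4-methylphenyl)-3,4-dimethylpent-4-enoic acid F2. (COCl)2 converts it into (3R)-3-(2-methoxy-4-methylphenyl)-3,4-dimethylpent-4-enoyl chloride F3, and excess CH2N2 gives (4R)-1-diazo-4-(2-methoxy-4-methylphenyl)-4,5-dimethylhex-5-en-2-one F4. Rh2(OAc)4 in CH2Cl2 then adds the ketocarbene to the 1,1-disubstituted alkene (intramolecular cyclopropanation); after chromatographic removal of the isomer with the cyclopropane on the other face this gives 15, and the route continues with step 9.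

Step 6. Electrophilic bromine may attack the electron-rich alkene or arene instead of the dienol ether, or brominate twice. Fallback without electrophilic halogen, setting out from 9 and rejoining at 11: the dianion of 9 (NaH, then n-BuLi, THF) is oxidised at the γ-carbon with 2-(phenylsulfonyl)-3-phenyloxaziridine at −78 °C to (1R,2S,5R)-menthyl (6Z)-4-hydroxy-7-(2-methoxy-4-methylphenyl)-6-methyl-3-oxooct-6-enoate F5. MsCl and Et3N give the 4-(methanesulfonyloxy) analogue F6, and LiBr in acetone (SN2 next to the ketone) gives 11.

Step 8. The hindered secondary ester may be cleaved incompletely, or the activated cyclopropane may open at 150 °C. Fallback, setting out from 13 and rejoining at 15: DMAP-catalysed ester exchange with allyl alcohol (toluene, 110 °C, 4 Å sieves) gives prop-2-en-1-yl (1R,4R,5S)-4-(2-methoxy-4-methylphenyl)-4,5-dimethyl-2-oxobicyclo[3.1.0]hexane-3-carboxylate F7. Pd(PPh3)4 with morpholine in THF at rt removes the allyl group, and the acid decarboxylates to 15.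

**Further compounds**

F1 | step 7 | ethyl 3-(2-methoxy-4-methylphenyl)-3,4-dimethylpent-4-enoate (racemic) | CCOC(=O)CC(C)(C(C)=C)c1ccc(C)cc1OC
F2 | step 7 | (3R)-3-(2-methoxy-4-methylphenyl)-3,4-dimethylpent-4-enoic acid | OC(=O)C[C@](C)(C(C)=C)c1ccc(C)cc1OC
F3 | step 7 | (3R)-3-(2-methoxy-4-methylphenyl)-3,4-dimethylpent-4-enoyl chloride | ClC(=O)C[C@](C)(C(C)=C)c1ccc(C)cc1OC
F4 | step 7 | (4R)-1-diazo-4-(2-methoxy-4-methylphenyl)-4,5-dimethylhex-5-en-2-one | [N-]=[N+]=CC(=O)C[C@](C)(C(C)=C)c1ccc(C)cc1OC
F5 | step 6 | (1R,2S,5R)-menthyl (6Z)-4-hydroxy-7-(2-methoxy-4-methylphenyl)-6-methyl-3-oxooct-6-enoate (both C-4 epimers) | C/C(c1ccc(C)cc1OC)=C(C)/CC(O)C(=O)CC(=O)O[C@@H]1C[C@H](C)CC[C@H]1C(C)C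
F6 | step 6 | (1R,2S,5R)-menthyl (6Z)-4-(methanesulfonyloxy)-7-(2-methoxy-4-methylphenyl)-6-methyl-3-oxooct-6-enoate (both C-4 epimers) | C/C(c1ccc(C)cc1OC)=C(C)/CC(OS(C)(=O)=O)C(=O)CC(=O)O[C@@H]1C[C@H](C)CC[C@H]1C(C)C
F7 | step 8 | prop-2-en-1-yl (1R,4R,5S)-4-(2-methoxy-4-methylphenyl)-4,5-dimethyl-2-oxobicyclo[3.1.0]hexane-3-carboxylate (C-3 not defined) | COc1cc(C)ccc1[C@]2(C)C(C(=O)OCC=C)C(=O)[C@@H]3C[C@@]32C
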